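**Plan**

1. Rings: ring 1 is the dihydrobenzofuran with the 7-OH, ring 2 the dihydrobenzofuran that carries the stilbene at C6, ring 3 the 6-hydroxy-dihydrobenzofuran bonded through C4 to C3 of ring 2. Cuts: the central E-alkene (Heck); C2–C3 of ring 1 and of ring 2 (carbene C–H insertion); in ring 3 both O1–C2 and C3a–C3, which leaves a p-quinone and tri-O-benzylresveratrol.
2. Enabling feature: the benzene ring of ring 3 is a resorcinol in which C3a is ortho to O1 and para to the C6 oxygen, C5 (para to O1) is a free CH and C4 carries carbon. It can therefore enter as a 1,4-benzoquinone (carbonyls at C7a and C5) with an ester at C4, which makes C3a the electrophile, while the 4-oxyphenyl ring on C2 stabilises the cation that O1 then captures.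
3. Forward: quinone ester plus tri-O-benzylresveratrol gives ring 3 in one formal [3+2] cycloaddition; the temporary C5 oxygen is removed via its triflate; the activating ester becomes C3 of ring 2 (Weinreb amide, diaryl ketone, hydrazone, diazo, insertion); ring 1 is built the same way from 2,3-dihydroxybenzaldehyde; a Heck coupling joins the halves; nine benzyl ethers are removed last.
4. Stereochemistry: ring 3 (2S,3S) from the chiral copper Lewis acid in the cycloaddition, trans by ring closure; C3 of ring 2 (R) and of ring 1 (S) from enantiomeric dirhodium carboxylate catalysts, the cis insertion products being epimerised at C2 with acid to the trans rings; the alkene is E from the Heck reaction.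

Key step: step 4

Assumption: the sense of induction written for Rh2(R-PTAD)4 and Rh2(S-PTAD)4 (steps 11 and 19) is a working assignment; if a catalyst favours the opposite sense, its enantiomer is used and nothing else changes. In step 4 whichever enantiomer of Cu(OTf)2/t-Bu-box delivers (2S,3S)-6 is taken.

**Route**

Step 1
Reactants: 1 (E)-resveratrol
Product: 2 tri-O-benzylresveratrol [(E)-3,5,4'-tris(benzyloxy)stilbene]
Conditions: BnBr (3.6 equiv), K2CO3, DMF, 60 °C
Reagents that add atoms: benzyl bromide, BrCc1ccccc1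
Why: Williamson ether synthesis on the three phenols should give the tribenzyl ether without touching the E-alkene; no stereocenter is formed.

Step 2
Reactants: 3 methyl 2,3-dihydroxybenzoate
Product: 4 methyl 3-(benzyloxy)-2-hydroxybenzoate
Conditions: BnBr (1.0 equiv), K2CO3 (1.1 equiv), acetone, reflux
Reagents that add atoms: benzyl bromide, BrCc1ccccc1
Why: Williamson etherification should occur only at the 3-hydroxyl because the 2-hydroxyl is held in a hydrogen bond to the ester carbonyl; no stereocenter is formed.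

Step 3
Reactants: 4 methyl 3-(benzyloxy)-2-hydroxybenzoate
Product: 5 quinone ester methyl 5-(benzyloxy)-3,6-dioxocyclohexa-1,4-diene-1-carboxylate
Conditions: (KSO3)2NO (2.5 equiv), KH2PO4, H2O/acetone, 0 °C to rt; extracted and used at once
Reagents that add atoms: potassium nitrosodisulfonate (Fremy's salt), [K+].[K+].[O-]S(=O)(=O)N([O])S(=O)(=O)[O-]
Why: Teuber oxidation of a phenol with a free para position should give the p-quinone, the new carbonyl oxygen coming from the nitroxyl radical; no stereocenter is formed.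

Step 4
Reactants: 5 quinone ester, 2 tri-O-benzylresveratrol
Product: 6 ring-3 phenol ester methyl (2S,3S)-6-(benzyloxy)-2-[4-(benzyloxy)phenyl]-3-[3,5-bis(benzyloxy)phenyl]-5-hydroxy-2,3-dihydro-1-benzofuran-4-carboxylate
Conditions: Cu(OTf)2 (10 mol %), the appropriate enantiomer of t-Bu-box (12 mol %), 4 Å MS, CH2Cl2, −40 to 0 °C
Reagents that add atoms: none
Why: Quinone 5 binds the copper–bis(oxazoline) Lewis acid through its C6 carbonyl oxygen and its ester carbonyl, which makes ring carbon C2 a doubly activated Michael acceptor; the stilbene attacks it with the alkene carbon that bears the 3,5-bis(benzyloxy)phenyl ring, because only then does the cation sit next to the 4-benzyloxyphenyl ring, and the C3 carbonyl oxygen of the quinone closes onto that cation before the adduct tautomerises to the phenol. The closest known reaction type is the Lewis-acid-promoted formal [3+2] cycloaddition of 2-alkoxy- and 2-alkoxycarbonyl-1,4-benzoquinones with 1-arylpropenes and styrenes, including its enantioselective variants with chiral titanium or copper Lewis acids. The dihydrofuran of ring 3 closes by 5-exo-trig capture of the benzylic cation by oxygen after the intermolecular conjugate addition. C3 is set in the C–C bond formation by the bis(oxazoline) ligand, which shields one face of the chelated quinone, and C2 is set in the ring closure, trans to the C3 aryl group for steric reasons. The step needs regioselectivity at both partners, [3+2] over [2+2] closure and enantioselectivity: the ester and the neighbouring benzyloxy group both direct attack to C2 of 5, the para-benzyloxy group fixes the polarity of the alkene, and the two-point chelate gives the ligand a rigid substrate. Because the new C–C bond of the zwitterion rotates freely, an E/Z mixture of 2 and any cyclobutane from [2+2] closure (which reopens with release of strain) should funnel into the same trans-dihydrobenzofuran.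

Step 5
Reactants: 6 ring-3 phenol ester
Product: 7 C5 triflate methyl (2S,3S)-6-(benzyloxy)-2-[4-(benzyloxy)phenyl]-3-[3,5-bis(benzyloxy)phenyl]-5-{[(trifluoromethyl)sulfonyl]oxy}-2,3-dihydro-1-benzofuran-4-carboxylate
Conditions: Tf2O (1.3 equiv), pyridine, CH2Cl2, 0 °C
Reagents that add atoms: trifluoromethanesulfonic anhydride, O=S(=O)(OS(=O)(=O)C(F)(F)F)C(F)(F)F
Why: O-sulfonylation of the only free phenol turns the temporary C5 oxygen into a leaving group; the stereocenters are not involved.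

Step 6
Reactants: 7 C5 triflate
Product: 8 deoxygenated ester methyl (2S,3S)-6-(benzyloxy)-2-[4-(benzyloxy)phenyl]-3-[3,5-bis(benzyloxy)phenyl]-2,3-dihydro-1-benzofuran-4-carboxylate
Conditions: Pd(OAc)2 (5 mol %), dppf (6 mol %), HCO2H, Et3N, DMF, 70 °C
Reagents that add atoms: none
Why: Palladium-catalysed formate reduction of an aryl triflate (oxidative addition, decarboxylation of formate, C–H reductive elimination) should remove the helper oxygen and spare the benzyl ethers, since neither hydrogen gas nor a heterogeneous catalyst is present.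

Step 7
Reactants: 8 deoxygenated ester
Product: 9 Weinreb amide (2S,3S)-6-(benzyloxy)-2-[4-(benzyloxy)phenyl]-3-[3,5-bis(benzyloxy)phenyl]-N-methoxy-N-methyl-2,3-dihydro-1-benzofuran-4-carboxamide
Conditions: MeNH(OMe)·HCl (3 equiv), i-PrMgCl (6 equiv), THF, −15 °C to rt
Reagents that add atoms: N,O-dimethylhydroxylamine hydrochloride, CNOC.Cl
Why: Aminolysis of the methyl ester by the magnesium amide of N,O-dimethylhydroxylamine (Weinreb amide synthesis) prepares the carbonyl for a single aryllithium addition.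

Step 8
Reactants: 10 5-bromo-2-iodophenol, 11 4-(benzyloxy)benzyl chloride
Product: 12 4-bromo-1-iodo-2-{[4-(benzyloxy)phenyl]methoxy}benzene
Conditions: K2CO3, DMF, 50 °C
Reagents that add atoms: none
Why: Williamson etherification of the phenol with the benzylic chloride installs the carbon that becomes C2 of ring 2 together with its aryl group.

Step 9
Reactants: 12 4-bromo-1-iodo-2-{[4-(benzyloxy)phenyl]methoxy}benzene, 9 Weinreb amide
Product: 14 diaryl ketone (4-bromo-2-{[4-(benzyloxy)phenyl]methoxy}phenyl)[ring-3 C4-yl]methanone, via aryllithium 13 (not isolated)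
Conditions: n-BuLi (1.0 equiv), THF, −78 °C; then 9, −78 to −20 °C; aq NH4Cl
Reagents that add atoms: none
Why: Iodine–lithium exchange is much faster than bromine–lithium exchange, so the aryllithium keeps its bromine, and its addition to the Weinreb amide stops at the chelated tetrahedral intermediate (Weinreb ketone synthesis).

Step 10
Reactants: 14 diaryl ketone
Product: 15 hydrazone of 14
Conditions: N2H4·H2O (20 equiv), AcOH (cat.), EtOH, 80 °C
Reagents that add atoms: hydrazine hydrate, NN.O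
Why: Condensation of the diaryl ketone with hydrazine gives the N-unsubstituted hydrazone that serves as diazo precursor; its E/Z geometry is irrelevant.

Step 11
Reactants: 15 hydrazone
Product: 17 cis ring-2 bromide with ring 2 (2S,3R) and ring 3 (2S,3S), via diazo compound 16 (not isolated)
Conditions: MnO2 (10 equiv), CH2Cl2, 0 °C, filtration; then Rh2(R-PTAD)4 (1 mol %), CH2Cl2, 0 °C to rt
Reagents that add atoms: none
Why: Oxidation of the hydrazone gives the diaryldiazomethane, whose rhodium carbene inserts into the benzylic C–H bond of the ortho 4-(benzyloxy)benzyl ether (intramolecular 1,5 C–H insertion of a donor/donor carbene); this closes ring 2 at C2–C3 with the aryl groups cis, and the chiral carboxylate ligands fix C3 as R.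

Step 12
Reactants: 17 cis ring-2 bromide
Product: 18 trans ring-2 bromide with ring 2 (2R,3R) and ring 3 (2S,3S)
Conditions: BF3·OEt2 (0.3 equiv), CH2Cl2, −20 to 0 °C
Reagents that add atoms: none
Why: Reversible Lewis-acid heterolysis of the O1–C2 bond of ring 2 to the 4-(benzyloxy)benzylic cation and 5-exo-trig re-closure (thermodynamic epimerisation) should invert C2 to the more stable trans arrangement, while C3 is untouched and ring 3, already trans, can only re-close to itself.

Step 13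
Reactants: 19 2,3-dihydroxybenzaldehyde
Product: 20 3-(benzyloxy)-2-hydroxybenzaldehyde
Conditions: NaH (2.2 equiv), DMSO, rt; BnBr (1.0 equiv); aq HCl
Reagents that add atoms: benzyl bromide, BrCc1ccccc1
Why: Williamson alkylation of the dianion takes place at the more nucleophilic 3-phenoxide, the 2-phenoxide being conjugated with the aldehyde.

Step 14
Reactants: 20 3-(benzyloxy)-2-hydroxybenzaldehyde
Product: 21 3-(benzyloxy)-5-bromo-2-hydroxybenzaldehyde
Conditions: Br2 (1.05 equiv), NaOAc, AcOH, rt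
Reagents that add atoms: bromine, BrBr
Why: Electrophilic aromatic bromination goes para to the free phenol and thus marks the carbon that later carries the stilbene.

Step 15
Reactants: 21 3-(benzyloxy)-5-bromo-2-hydroxybenzaldehyde, 11 4-(benzyloxy)benzyl chloride
Product: 22 3-(benzyloxy)-2-{[4-(benzyloxy)phenyl]methoxy}-5-bromobenzaldehyde
Conditions: K2CO3, DMF, 50 °C
Reagents that add atoms: none
Why: Williamson etherification of the remaining phenol installs the benzylic CH2 that becomes C2 of ring 1.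

Step 16
Reactants: 23 1,3-bis(benzyloxy)-5-bromobenzene, 22 3-(benzyloxy)-2-{[4-(benzyloxy)phenyl]methoxy}-5-bromobenzaldehyde
Product: 25 racemic diarylmethanol, via Grignard reagent 24 (not isolated)
Conditions: Mg, I2 (cat.), THF, 50 °C; then 22, THF, −20 to 0 °C; aq NH4Cl
Reagents that add atoms: none
Why: Grignard addition to the aldehyde forms the diaryl carbinol without exchange at the aryl bromide; the carbinol center is racemic and is erased in the next step.

Step 17
Reactants: 25 racemic diarylmethanol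
Product: 26 diaryl ketone [3,5-bis(benzyloxy)phenyl](3-(benzyloxy)-2-{[4-(benzyloxy)phenyl]methoxy}-5-bromophenyl)methanone
Conditions: MnO2 (15 equiv), CH2Cl2, rt
Reagents that add atoms: none
Why: MnO2 oxidation of a doubly benzylic alcohol gives the benzophenone and leaves benzyl ethers and the aryl bromide alone.

Step 18
Reactants: 26 diaryl ketone
Product: 27 hydrazone of 26
Conditions: N2H4·H2O (20 equiv), AcOH (cat.), EtOH, 80 °C
Reagents that add atoms: hydrazine hydrate, NN.O
Why: Hydrazone formation by condensation provides the diazo precursor for ring 1.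

Step 19
Reactants: 27 hydrazone
Product: 29 cis ring-1 bromide (2R,3S)-7-(benzyloxy)-2-[4-(benzyloxy)phenyl]-3-[3,5-bis(benzyloxy)phenyl]-5-bromo-2,3-dihydro-1-benzofuran, via diazo compound 28 (not isolated)
Conditions: MnO2 (10 equiv), CH2Cl2, 0 °C, filtration; then Rh2(S-PTAD)4 (1 mol %), CH2Cl2, 0 °C to rt
Reagents that add atoms: none
Why: The same oxidation and intramolecular 1,5 C–H insertion of the diaryl rhodium carbene closes ring 1 at C2–C3 cis, and the enantiomeric catalyst fixes C3 as S; the neighbouring 3-benzyloxy group cannot be reached by the carbene.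

Step 20
Reactants: 29 cis ring-1 bromide
Product: 30 trans ring-1 bromide (2S,3S)-7-(benzyloxy)-2-[4-(benzyloxy)phenyl]-3-[3,5-bis(benzyloxy)phenyl]-5-bromo-2,3-dihydro-1-benzofuran
Conditions: BF3·OEt2 (0.3 equiv), CH2Cl2, −20 to 0 °C
Reagents that add atoms: none
Why: Acid-mediated epimerisation at C2 through reversible O1–C2 heterolysis and re-closure should give the thermodynamically preferred trans ring with C3 unchanged.

Step 21
Reactants: 30 trans ring-1 bromide
Product: 31 ring-1 styrene (2S,3S)-7-(benzyloxy)-2-[4-(benzyloxy)phenyl]-3-[3,5-bis(benzyloxy)phenyl]-5-ethenyl-2,3-dihydro-1-benzofuran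
Conditions: vinylboronic acid pinacol ester (1.5 equiv), PdCl2(dppf) (5 mol %), K2CO3, 1,4-dioxane/H2O, 80 °C
Reagents that add atoms: vinylboronic acid pinacol ester, C=CB1OC(C)(C)C(C)(C)O1
Why: Suzuki–Miyaura coupling of the aryl bromide with the vinylboronate installs the terminal alkene without affecting the stereocenters.

Step 22
Reactants: 18 trans ring-2 bromide, 31 ring-1 styrene
Product: 32 nona-O-benzyl ether of the target
Conditions: Pd(OAc)2 (5 mol %), P(o-tol)3 (10 mol %), Et3N, DMF, 100 °C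
Reagents that add atoms: none
Why: Mizoroki–Heck coupling of the unhindered aryl bromide with the styrene should give the stilbene, E by syn insertion and syn β-hydride elimination.

Step 23
Reactants: 32 nona-O-benzyl ether
Product: 33 target CNP0265934.1
Conditions: BCl3 (30 equiv), pentamethylbenzene (30 equiv), CH2Cl2, −78 to −40 °C; then MeOH
Reagents that add atoms: none
Why: Lewis-acid debenzylation with pentamethylbenzene as a non-basic benzyl-cation scavenger should cleave all nine benzyl ethers at low temperature without reducing the stilbene, and any reversible opening of an O1–C2 bond re-closes to the trans ring already present.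

**Compound list**

1 | (E)-resveratrol, 5-[(E)-2-(4-hydroxyphenyl)ethenyl]benzene-1,3-diol | Oc1ccc(/C=C/c2cc(O)cc(O)c2)cc1 | starting material
2 | 1,3-bis(benzyloxy)-5-{(E)-2-[4-(benzyloxy)phenyl]ethenyl}benzene | C(Oc1ccc(/C=C/c2cc(OCc3ccccc3)cc(OCc3ccccc3)c2)cc1)c1ccccc1 | intermediate
3 | methyl 2,3-dihydroxybenzoate | COC(=O)c1cccc(O)c1O | starting material
4 | methyl 3-(benzyloxy)-2-hydroxybenzoate | COC(=O)c1cccc(OCc2ccccc2)c1O | intermediate
5 | methyl 5-(benzyloxy)-3,6-dioxocyclohexa-1,4-diene-1-carboxylate | COC(=O)C1=CC(=O)C=C(OCc2ccccc2)C1=O | intermediate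
6 | methyl (2S,3S)-6-(benzyloxy)-2-[4-(benzyloxy)phenyl]-3-[3,5-bis(benzyloxy)phenyl]-5-hydroxy-2,3-dihydro-1-benzofuran-4-carboxylate | COC(=O)c1c(O)c(OCc2ccccc2)cc2c1[C@H](c1cc(OCc3ccccc3)cc(OCc3ccccc3)c1)[C@@H](c1ccc(OCc3ccccc3)cc1)O2 | intermediate
7 | methyl (2S,3S)-6-(benzyloxy)-2-[4-(benzyloxy)phenyl]-3-[3,5-bis(benzyloxy)phenyl]-5-{[(trifluoromethyl)sulfonyl]oxy}-2,3-dihydro-1-benzofuran-4-carboxylate | COC(=O)c1c(OS(=O)(=O)C(F)(F)F)c(OCc2ccccc2)cc2c1[C@H](c1cc(OCc3ccccc3)cc(OCc3ccccc3)c1)[C@@H](c1ccc(OCc3ccccc3)cc1)O2 | intermediate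
8 | methyl (2S,3S)-6-(benzyloxy)-2-[4-(benzyloxy)phenyl]-3-[3,5-bis(benzyloxy)phenyl]-2,3-dihydro-1-benzofuran-4-carboxylate | COC(=O)c1cc(OCc2ccccc2)cc2c1[C@H](c1cc(OCc3ccccc3)cc(OCc3ccccc3)c1)[C@@H](c1ccc(OCc3ccccc3)cc1)O2 | intermediate
9 | (2S,3S)-6-(benzyloxy)-2-[4-(benzyloxy)phenyl]-3-[3,5-bis(benzyloxy)phenyl]-N-methoxy-N-methyl-2,3-dihydro-1-benzofuran-4-carboxamide | CON(C)C(=O)c1cc(OCc2ccccc2)cc2c1[C@H](c1cc(OCc3ccccc3)cc(OCc3ccccc3)c1)[C@@H](c1ccc(OCc3ccccc3)cc1)O2 | intermediate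
10 | 5-bromo-2-iodophenol | Oc1cc(Br)ccc1I | starting material
11 | 1-(benzyloxy)-4-(chloromethyl)benzene | ClCc1ccc(OCc2ccccc2)cc1 | starting material
12 | 4-bromo-1-iodo-2-{[4-(benzyloxy)phenyl]methoxy}benzene | Brc1ccc(I)c(OCc2ccc(OCc3ccccc3)cc2)c1 | intermediate
13 | (4-bromo-2-{[4-(benzyloxy)phenyl]methoxy}phenyl)lithium | [Li]c1ccc(Br)cc1OCc1ccc(OCc2ccccc2)cc1 | intermediate
14 | (4-bromo-2-{[4-(benzyloxy)phenyl]methoxy}phenyl){(2S,3S)-6-(benzyloxy)-2-[4-(benzyloxy)phenyl]-3-[3,5-bis(benzyloxy)phenyl]-2,3-dihydro-1-benzofuran-4-yl}methanone | O=C(c1ccc(Br)cc1OCc1ccc(OCc2ccccc2)cc1)c1cc(OCc2ccccc2)cc2c1[C@H](c1cc(OCc3ccccc3)cc(OCc3ccccc3)c1)[C@@H](c1ccc(OCc3ccccc3)cc1)O2 | intermediate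
15 | hydrazone of 14 (E/Z mixture) | NN=C(c1ccc(Br)cc1OCc1ccc(OCc2ccccc2)cc1)c1cc(OCc2ccccc2)cc2c1[C@H](c1cc(OCc3ccccc3)cc(OCc3ccccc3)c1)[C@@H](c1ccc(OCc3ccccc3)cc1)O2 | intermediate
16 | (2S,3S)-6-(benzyloxy)-2-[4-(benzyloxy)phenyl]-3-[3,5-bis(benzyloxy)phenyl]-4-[(4-bromo-2-{[4-(benzyloxy)phenyl]methoxy}phenyl)(diazo)methyl]-2,3-dihydro-1-benzofuran | [N-]=[N+]=C(c1ccc(Br)cc1OCc1ccc(OCc2ccccc2)cc1)c1cc(OCc2ccccc2)cc2c1[C@H](c1cc(OCc3ccccc3)cc(OCc3ccccc3)c1)[C@@H](c1ccc(OCc3ccccc3)cc1)O2 | intermediate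
17 | (2S,3S)-6-(benzyloxy)-2-[4-(benzyloxy)phenyl]-3-[3,5-bis(benzyloxy)phenyl]-4-{(2S,3R)-2-[4-(benzyloxy)phenyl]-6-bromo-2,3-dihydro-1-benzofuran-3-yl}-2,3-dihydro-1-benzofuran | Brc1ccc2c(c1)O[C@H](c1ccc(OCc3ccccc3)cc1)[C@@H]2c1cc(OCc2ccccc2)cc2c1[C@H](c1cc(OCc3ccccc3)cc(OCc3ccccc3)c1)[C@@H](c1ccc(OCc3ccccc3)cc1)O2 | intermediate
18 | (2S,3S)-6-(benzyloxy)-2-[4-(benzyloxy)phenyl]-3-[3,5-bis(benzyloxy)phenyl]-4-{(2R,3R)-2-[4-(benzyloxy)phenyl]-6-bromo-2,3-dihydro-1-benzofuran-3-yl}-2,3-dihydro-1-benzofuran | Brc1ccc2c(c1)O[C@@H](c1ccc(OCc3ccccc3)cc1)[C@@H]2c1cc(OCc2ccccc2)cc2c1[C@H](c1cc(OCc3ccccc3)cc(OCc3ccccc3)c1)[C@@H](c1ccc(OCc3ccccc3)cc1)O2 | intermediate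
19 | 2,3-dihydroxybenzaldehyde | O=Cc1cccc(O)c1O | starting material
20 | 3-(benzyloxy)-2-hydroxybenzaldehyde | O=Cc1cccc(OCc2ccccc2)c1O | intermediate
21 | 3-(benzyloxy)-5-bromo-2-hydroxybenzaldehyde | O=Cc1cc(Br)cc(OCc2ccccc2)c1O | intermediate
22 | 3-(benzyloxy)-2-{[4-(benzyloxy)phenyl]methoxy}-5-bromobenzaldehyde | O=Cc1cc(Br)cc(OCc2ccccc2)c1OCc1ccc(OCc2ccccc2)cc1 | intermediate
23 | 1,3-bis(benzyloxy)-5-bromobenzene | Brc1cc(OCc2ccccc2)cc(OCc2ccccc2)c1 | starting material
24 | [3,5-bis(benzyloxy)phenyl]magnesium bromide | Br[Mg]c1cc(OCc2ccccc2)cc(OCc2ccccc2)c1 | intermediate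
25 | rac-[3,5-bis(benzyloxy)phenyl](3-(benzyloxy)-2-{[4-(benzyloxy)phenyl]methoxy}-5-bromophenyl)methanol | OC(c1cc(OCc2ccccc2)cc(OCc2ccccc2)c1)c1cc(Br)cc(OCc2ccccc2)c1OCc1ccc(OCc2ccccc2)cc1 | intermediate
26 | [3,5-bis(benzyloxy)phenyl](3-(benzyloxy)-2-{[4-(benzyloxy)phenyl]methoxy}-5-bromophenyl)methanone | O=C(c1cc(OCc2ccccc2)cc(OCc2ccccc2)c1)c1cc(Br)cc(OCc2ccccc2)c1OCc1ccc(OCc2ccccc2)cc1 | intermediate
27 | hydrazone of 26 (E/Z mixture) | NN=C(c1cc(OCc2ccccc2)cc(OCc2ccccc2)c1)c1cc(Br)cc(OCc2ccccc2)c1OCc1ccc(OCc2ccccc2)cc1 | intermediate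
28 | 1-(benzyloxy)-5-bromo-2-{[4-(benzyloxy)phenyl]methoxy}-3-{[3,5-bis(benzyloxy)phenyl](diazo)methyl}benzene | [N-]=[N+]=C(c1cc(OCc2ccccc2)cc(OCc2ccccc2)c1)c1cc(Br)cc(OCc2ccccc2)c1OCc1ccc(OCc2ccccc2)cc1 | intermediate
29 | (2R,3S)-7-(benzyloxy)-2-[4-(benzyloxy)phenyl]-3-[3,5-bis(benzyloxy)phenyl]-5-bromo-2,3-dihydro-1-benzofuran | C(Oc1ccc([C@@H]2Oc3c(OCc4ccccc4)cc(Br)cc3[C@@H]2c2cc(OCc3ccccc3)cc(OCc3ccccc3)c2)cc1)c1ccccc1 | intermediate
30 | (2S,3S)-7-(benzyloxy)-2-[4-(benzyloxy)phenyl]-3-[3,5-bis(benzyloxy)phenyl]-5-bromo-2,3-dihydro-1-benzofuran | C(Oc1ccc([C@H]2Oc3c(OCc4ccccc4)cc(Br)cc3[C@@H]2c2cc(OCc3ccccc3)cc(OCc3ccccc3)c2)cc1)c1ccccc1 | intermediate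
31 | (2S,3S)-7-(benzyloxy)-2-[4-(benzyloxy)phenyl]-3-[3,5-bis(benzyloxy)phenyl]-5-ethenyl-2,3-dihydro-1-benzofuran | C(Oc1ccc([C@H]2Oc3c(OCc4ccccc4)cc(C=C)cc3[C@@H]2c2cc(OCc3ccccc3)cc(OCc3ccccc3)c2)cc1)c1ccccc1 | intermediate
32 | (2S,3S)-7-(benzyloxy)-2-[4-(benzyloxy)phenyl]-3-[3,5-bis(benzyloxy)phenyl]-5-[(E)-2-{(2R,3R)-2-[4-(benzyloxy)phenyl]-3-[(2S,3S)-6-(benzyloxy)-2-[4-(benzyloxy)phenyl]-3-[3,5-bis(benzyloxy)phenyl]-2,3-dihydro-1-benzofuran-4-yl]-2,3-dihydro-1-benzofuran-6-yl}ethenyl]-2,3-dihydro-1-benzofuran | C(Oc1ccc([C@H]2Oc3c(OCc4ccccc4)cc(/C=C/c4ccc5c(c4)O[C@@H](c4ccc(OCc6ccccc6)cc4)[C@@H]5c4cc(OCc6ccccc6)cc5c4[C@H](c4cc(OCc6ccccc6)cc(OCc6ccccc6)c4)[C@@H](c4ccc(OCc6ccccc6)cc4)O5)cc3[C@@H]2c2cc(OCc3ccccc3)cc(OCc3ccccc3)c2)cc1)c1ccccc1 | intermediate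
33 | 5-[(2S,3S)-5-{(E)-2-[(2R,3R)-3-[(2S,3S)-3-(3,5-dihydroxyphenyl)-6-hydroxy-2-(4-hydroxyphenyl)-2,3-dihydro-1-benzofuran-4-yl]-2-(4-hydroxyphenyl)-2,3-dihydro-1-benzofuran-6-yl]ethenyl}-7-hydroxy-2-(4-hydroxyphenyl)-2,3-dihydro-1-benzofuran-3-yl]benzene-1,3-diol | Oc1ccc([C@H]2Oc3c(O)cc(/C=C/c4ccc5c(c4)O[C@@H](c4ccc(O)cc4)[C@@H]5c4cc(O)cc5c4[C@H](c4cc(O)cc(O)c4)[C@@H](c4ccc(O)cc4)O5)cc3[C@@H]2c2cc(O)cc(O)c2)cc1 | target

**Count and risks**

Total step count: 23. Longest linear sequence: 12 steps (steps 2–7, 9–12, 22 and 23, from methyl 2,3-dihydroxybenzoate).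

Steps most likely to fail:

1. Step 4 (key annulation). The 1,2-diarylethene is a weaker π-nucleophile than a styrene, so the catalysed pathway may be slow, and an unselective background addition or arene attack by the 3,5-bis(benzyloxy)phenyl ring may erode the enantiomeric purity. The fallback sets out from 5 and 2 and returns at 6. The annulation is run with an achiral promoter (Sc(OTf)3, CH2Cl2, −40 °C), which should give the racemic trans adduct rac-6 F1. Acylation of its phenol with (1S)-camphanic chloride (Et3N, DMAP, CH2Cl2) gives the camphanate of the (2S,3S) enantiomer F2 beside the camphanate of the (2R,3R) enantiomer F3. The two diastereomers are separated by crystallisation or chromatography, and F2 is cleaved with K2CO3 in MeOH to 6. The absolute configuration then comes from a classical resolution and no longer from the catalyst.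

2. Step 11 (ring-2 insertion). Catalyst and ring-3 stereocenters may be mismatched, which would give poor facial selectivity, or the hindered carbene may be captured by the neighbouring electron-rich 3,5-bis(benzyloxy)phenyl ring before it inserts. The fallback sets out from 14 and returns at 18. Lithium 2,2,6,6-tetramethylpiperidide (LiTMP) in THF at −78 °C deprotonates the ArOCH2Ar position, and the carbanion adds to the ketone (anionic 5-exo cyclisation, known for 2-(benzyloxy)benzophenones); this should give the 3-hydroxy-2,3-dihydrobenzofuran F4 as a mixture of isomers. Ionic deoxygenation with Et3SiH and BF3·OEt2 in CH2Cl2 (hydride capture of the C3 cation, C2 equilibrating to trans under the same acid) should give 18 together with its ring-2 (2S,3S) diastereomer F5, which is removed by chromatography. This path uses no carbene and relies on separating diastereomers for ring 2.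

3. Step 23 (global debenzylation). With nine ethers to cleave, the Lewis acid may ionise the benzylic O1–C2 bonds, which invites Friedel–Crafts attack on the stilbene or leaves partly benzylated material, and the nonaphenol oxidises easily on handling. The fallback sets out from 30 and 18 and returns at 33; the benzyl ethers are exchanged for acetates on the two halves before the alkene exists. 30 is debenzylated (BCl3, pentamethylbenzene, CH2Cl2, −78 °C) to the ring-1 tetraphenol bromide F6 and acetylated (Ac2O, pyridine) to the ring-1 tetraacetate bromide F7; a Stille coupling with tributyl(vinyl)stannane (Pd(PPh3)4, toluene, 100 °C) converts F7 into the ring-1 tetraacetate styrene F8. 18 gives in the same way the pentaphenol bromide F9 and the pentaacetate bromide F10. Heck coupling of F10 with F8 (Pd(OAc)2, P(o-tol)3, Et3N, DMF, 90 °C) should give the nonaacetate F11, and K2CO3 in MeOH at 0 °C then frees 33 under mild base.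

**Further compounds**

F1 | step 4 | rac-6, 1:1 mixture of 6 and its (2R,3R) enantiomer | COC(=O)c1c(O)c(OCc2ccccc2)cc2c1[C@H](c1cc(OCc3ccccc3)cc(OCc3ccccc3)c1)[C@@H](c1ccc(OCc3ccccc3)cc1)O2.COC(=O)c1c(O)c(OCc2ccccc2)cc2c1[C@@H](c1cc(OCc3ccccc3)cc(OCc3ccccc3)c1)[C@H](c1ccc(OCc3ccccc3)cc1)O2
F2 | step 4 | (1S,4R)-camphanate of 6 at the C5 oxygen | COC(=O)c1c(OC(=O)[C@@]23CC[C@@](C)(C(=O)O2)C3(C)C)c(OCc2ccccc2)cc2c1[C@H](c1cc(OCc3ccccc3)cc(OCc3ccccc3)c1)[C@@H](c1ccc(OCc3ccccc3)cc1)O2
F3 | step 4 | (1S,4R)-camphanate of the (2R,3R) enantiomer of 6 | COC(=O)c1c(OC(=O)[C@@]23CC[C@@](C)(C(=O)O2)C3(C)C)c(OCc2ccccc2)cc2c1[C@@H](c1cc(OCc3ccccc3)cc(OCc3ccccc3)c1)[C@H](c1ccc(OCc3ccccc3)cc1)O2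
F4 | step 11 | 2-[4-(benzyloxy)phenyl]-6-bromo-3-{(2S,3S)-6-(benzyloxy)-2-[4-(benzyloxy)phenyl]-3-[3,5-bis(benzyloxy)phenyl]-2,3-dihydro-1-benzofuran-4-yl}-2,3-dihydro-1-benzofuran-3-ol (isomer mixture at the new centers) | Brc1ccc2c(c1)OC(c1ccc(OCc3ccccc3)cc1)C2(O)c1cc(OCc2ccccc2)cc2c1[C@H](c1cc(OCc3ccccc3)cc(OCc3ccccc3)c1)[C@@H](c1ccc(OCc3ccccc3)cc1)O2
F5 | step 11 | ring-2 (2S,3S) diastereomer of 18 | Brc1ccc2c(c1)O[C@H](c1ccc(OCc3ccccc3)cc1)[C@H]2c1cc(OCc2ccccc2)cc2c1[C@H](c1cc(OCc3ccccc3)cc(OCc3ccccc3)c1)[C@@H](c1ccc(OCc3ccccc3)cc1)O2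
F6 | step 23 | 5-[(2S,3S)-5-bromo-7-hydroxy-2-(4-hydroxyphenyl)-2,3-dihydro-1-benzofuran-3-yl]benzene-1,3-diol | Oc1ccc([C@H]2Oc3c(O)cc(Br)cc3[C@@H]2c2cc(O)cc(O)c2)cc1
F7 | step 23 | tetraacetate of F6 | CC(=O)Oc1ccc([C@H]2Oc3c(OC(C)=O)cc(Br)cc3[C@@H]2c2cc(OC(C)=O)cc(OC(C)=O)c2)cc1
F8 | step 23 | tetraacetate of the 5-ethenyl analogue of F6 | CC(=O)Oc1ccc([C@H]2Oc3c(OC(C)=O)cc(C=C)cc3[C@@H]2c2cc(OC(C)=O)cc(OC(C)=O)c2)cc1
F9 | step 23 | pentaphenol from 18, 5-[(2S,3S)-4-{(2R,3R)-6-bromo-2-(4-hydroxyphenyl)-2,3-dihydro-1-benzofuran-3-yl}-6-hydroxy-2-(4-hydroxyphenyl)-2,3-dihydro-1-benzofuran-3-yl]benzene-1,3-diol | Brc1ccc2c(c1)O[C@@H](c1ccc(O)cc1)[C@@H]2c1cc(O)cc2c1[C@H](c1cc(O)cc(O)c1)[C@@H](c1ccc(O)cc1)O2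
F10 | step 23 | pentaacetate of F9 | Brc1ccc2c(c1)O[C@@H](c1ccc(OC(C)=O)cc1)[C@@H]2c1cc(OC(C)=O)cc2c1[C@H](c1cc(OC(C)=O)cc(OC(C)=O)c1)[C@@H](c1ccc(OC(C)=O)cc1)O2
F11 | step 23 | nonaacetate of 33 | CC(=O)Oc1ccc([C@H]2Oc3c(OC(C)=O)cc(/C=C/c4ccc5c(c4)O[C@@H](c4ccc(OC(C)=O)cc4)[C@@H]5c4cc(OC(C)=O)cc5c4[C@H](c4cc(OC(C)=O)cc(OC(C)=O)c4)[C@@H](c4ccc(OC(C)=O)cc4)O5)cc3[C@@H]2c2cc(OC(C)=O)cc(OC(C)=O)c2)cc1
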